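## The problem

Compound 22 is a 5,7,4'-trihydroxyflavone whose ring B carries two different five-carbon chains on the carbons flanking the C4' hydroxyl: a prenyl group on C3' and a (2R)-2-hydroxy-3-methylbut-3-enyl group on C5'. Its only stereocentre is the secondary allylic carbinol carbon, two bonds out from ring B, and since nothing else in the molecule is stereogenic it must be set by a reagent or a catalyst. The two chains are isomeric isoprenoid units, so a route that installs them as equal groups must tell them apart later, whereas growing one of them from a different handle avoids this. The sensitive parts are the ortho-prenyl phenol (closes to a 2,2-dimethylchroman with acid), the isopropenyl carbinol (ionises or takes up the neighbouring phenol under acid), the two chain alkenes (no hydrogenolysis, no electrophilic oxidants), ring C (opened by hard nucleophiles) and the electron-rich ring A. The last operations therefore have to be close to neutral and non-reducing. The enabling feature is that the benzylic CH2 of the C5' chain sits on a ring carbon ortho to the C4' oxygen. Ring B can thus be unmasked as an ortho-quinone methide whose exocyclic carbon is this CH2, and an enamine of an O-silylated glycolaldehyde can deliver the oxygen-bearing carbon and its configuration in one bond formation. The phenol oxygen then holds the adduct as a six-membered lactol, and a carboxyl group at C1', para to that oxygen, activates the methide and later supplies C2 of the flavone.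

## Retrosynthesis

**Protecting groups.** The last bonds cut are the O–Si bond of the carbinol and the three O–allyl bonds of the phenols, leading from 22 through triphenol 21 to the fully protected flavone 20. Allyl and tert-butyldimethylsilyl groups are preferred to methoxymethyl or benzyl groups because zerovalent palladium and buffered fluoride remove them without acid or hydrogen. The forward steps only have to leave the chain alkenes and ring C alone.

**Ring C.** In 20 the O1–C2 bond is cut (cyclodehydration of diketone 18), then the C2–C3 bond (Claisen condensation), which gives ring B ester 15 and ring A ketone 17. Cutting the C2–C1' bond instead would need a cross-coupling with a metallated ring B that already carries both chains. Forming C2–C3 by an aldol condensation would need an oxidative ring closure that the alkenes would not tolerate. A thermal condensation with unprotected ring A would spare protecting groups but runs above 200 °C. The Claisen cut uses the ester of 15 as it stands. It asks for acylation of a ketone dianion by a deactivated benzoate and for a dehydration mild enough for a secondary silyl ether.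

**Isopropenyl group.** In 15 the C=CH2 bond is cut to methyl ketone 14 (Wittig), the ketone is traced to carbinol 13 and, minus the O-allyl group, to diol 12, and the C–CH3 bond is cut to lactol 10 (Grignard addition to the masked aldehyde). The aldehyde carbon of 10 thus ends as the fully substituted alkene carbon. A double methyl addition followed by dehydration would raise a regiochemical question that this sequence avoids. It costs four standard steps, and among the isolated compounds the stereocentre is α to a carbonyl group only in 14.

**Key disconnection.** Lactol 10 is opened at the ring O–C2 bond and at the bond between the benzylic CH2 and the oxygen-bearing carbon. This gives ortho-quinone methide 8, released from sulfone 6, and aldehyde 7. A cut between the carbinol carbon and the isopropenyl carbon would call for a carbonyl addition with no good handle for enantiocontrol. A cut at the aryl–CH2 bond would call for an epoxide opening with allylic transposition as competitor. The chosen cut uses the phenol already present, forms bond and stereocentre catalytically, and its partners are an achiral sulfone and a commercial two-carbon aldehyde. The forward reaction must control the enamine face and must outrun the self-reactions of a methide that has no substituent on its terminus.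

**Sulfone.** Sulfone 6 comes from benzylic alcohol 5 by exchange of hydroxyl for sulfinate, 5 from aldehyde 4 by reduction, and 4 from phenol 3 by cutting the aryl–CHO bond (ortho-formylation). Phenol 3 is cut at the aryl–prenyl bond to 1 and 2. With the prenyl group in place only one ortho position is free, so the one-carbon unit can only go where it is needed.

**Ring A ketone.** Ketone 17 comes from commercial 16 by cutting two O–allyl bonds. The chelated hydroxyl stays free and later becomes O1.

## Roads not taken

Alternative 1: Ring B is the last ring made. The C2'–C3' and C5'–C6' bonds are cut, so that acyclic ketone A1, (3R)-3-(tert-butyldimethylsilyloxy)-2,10-dimethylundeca-1,9-dien-6-one, supplies C3', C4' and C5' with both chains, and the chromon-2-yl vinamidinium salt A2 supplies C2', C1' and C6'. In the forward step KOtBu would enolise A1 on both sides and the two α-carbons would condense with the two termini of A2 to give phenol A3 directly.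
- Merits: the substitution pattern of ring B is fixed by construction, the 4'-hydroxyl appears unprotected, and the assembly is highly convergent. In these respects it is the better plan, since the chosen route must rely on C-prenylation selectivity and an ortho-functionalisation sequence.
- Weak points: the stereocentre of A1 is remote from its carbonyl group and needs its own asymmetric synthesis. A2 requires Vilsmeier-type chemistry that puts methoxymethyl ethers at risk. Alkoxide at the temperature of ring closure meets a chromone that adds nucleophiles at C2. The methoxymethyl groups of A3 must finally be removed with acid beside the free ortho-prenyl phenol and the allylic carbinol.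
- Comparison: against this convergence the chosen plan sets a key step that creates the stereocentre instead of importing it, and aromatic substitutions that are each directed to a single free ortho position.

Alternative 2: The cut is the C–O bond at the future carbinol carbon. The tris(methoxymethyl) ether of the 3',5'-diprenylflavone, A4, would be epoxidised once with KHSO5 and a fructose-derived chiral ketone (Shi epoxidation) to mono-epoxide A5, whose oxirane is later isomerised to the isopropenyl carbinol function.
- Merits: both chains come from one symmetric ring B, trisubstituted alkenes are the best substrates for this epoxidation, and one isomerisation replaces the four-step homologation (steps 6 to 9) of the chosen route. In step count this road is clearly shorter.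
- Weak points: the two prenyl groups of A4 are equivalent, so A5 can only be obtained statistically beside unchanged A4 and doubly epoxidised material, on an advanced intermediate. The isomerisation of A5 needs LiNEt2, hot Al(OiPr)3 or a selenide/selenoxide sequence, each awkward beside the chromone. The final acidic removal of three methoxymethyl groups exposes the acid-labile ortho-hydroxy allylic carbinol.
- Comparison: the chosen plan pays about three more steps. Against them it sets a non-statistical differentiation of the two chains, a stereocentre made on a small intermediate where its purity can be checked and corrected, and an end game without acid.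

Alternative 3: Ring A is cut at C4a–C5. The 4-hydroxy-2-pyrone A6, which carries the complete ring B on a 2,4-dioxobutyl tether at C6, would be opened by methoxide (KOH in methanol or Mg(OMe)2). The methylene carbanion next to the former pyrone would then attack the former lactone carbonyl and give the 2,4,6-trihydroxyphenyl diketone A7.
- Merits: it is biomimetic, it delivers ring A with free hydroxyls (a real advantage over the two allyl groups the chosen route spends on ring A), and A7 is one cyclodehydration away from the flavone skeleton.
- Weak points: ring A is the one part of the target that can be bought. A6 is a masked tetraketone that needs successive acylations of polycarbonyl anions on the fully elaborated ring B ester. The opened chain can also close in the aldol sense to a resorcylate, so the Claisen mode must be enforced by the base. Nothing in the sequence addresses the stereocentre.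
- Comparison: this road is longer and spends its key step on ring A. The chosen plan spends one step on protecting purchased ring A material and keeps its key step for the only stereocentre.

Key step: step 5

Assumption: on the usual shielding model for (E)-enamines the (S)-configured catalyst should give the (3R)-lactol; if the sense proved opposite, the (R)-catalyst would be used and nothing else would change.

## Route

Step 1
Reactants: 1 methyl 4-hydroxybenzoate; 2 prenyl bromide (1-bromo-3-methylbut-2-ene)
Product: 3 methyl 4-hydroxy-3-(3-methylbut-2-enyl)benzoate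
Conditions: 1 (1.5 equiv), NaH, toluene, 0 °C → rt; then 2, rt
Reagents that add atoms: none
Why: Ortho C-alkylation of the phenoxide ArONa of 1 in a non-polar solvent, where the tight ion pair shields oxygen and the allylic halide is delivered to the ortho carbon; the O-prenyl ether and the 3,5-diprenyl by-product are removed by chromatography and the cheap phenol is used in excess.

Step 2
Reactants: 3 methyl 4-hydroxy-3-(3-methylbut-2-enyl)benzoate
Product: 4 methyl 3-formyl-4-hydroxy-5-(3-methylbut-2-enyl)benzoate
Conditions: MgCl2, Et3N, (CH2O)n, MeCN, reflux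
Reagents that add atoms: paraformaldehyde (as formaldehyde), C=O
Why: Magnesium-mediated ortho-formylation of a phenol (Casnati–Skattebøl reaction): the phenoxide bound to MgCl2 directs formaldehyde to the only free ortho carbon and a second formaldehyde accepts hydride from the benzylic alkoxide; 4-hydroxybenzoates and isolated alkenes are tolerated.

Step 3
Reactants: 4 methyl 3-formyl-4-hydroxy-5-(3-methylbut-2-enyl)benzoate
Product: 5 methyl 4-hydroxy-3-(hydroxymethyl)-5-(3-methylbut-2-enyl)benzoate
Conditions: NaBH4, MeOH–THF, 0 °C
Reagents that add atoms: none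
Why: Borohydride reduction of a salicylaldehyde; the methyl benzoate and the alkene are inert at 0 °C.

Step 4
Reactants: 5 methyl 4-hydroxy-3-(hydroxymethyl)-5-(3-methylbut-2-enyl)benzoate
Product: 6 methyl 4-hydroxy-3-(3-methylbut-2-enyl)-5-[(4-methylphenyl)sulfonylmethyl]benzoate
Conditions: p-TolSO2H (1.5 equiv, freshly liberated from p-TolSO2Na), CH2Cl2, rt → 35 °C
Reagents that add atoms: p-toluenesulfinic acid, Cc1ccc(cc1)S(=O)O
Why: Acid-promoted substitution of an ortho-hydroxybenzyl alcohol by sulfinate at sulfur (through the protonated carbinol and its quinone methide), the usual preparation of 2-(sulfonylmethyl)phenols; the sulfinic acid is too weak to cyclise the ortho-prenyl phenol at this temperature.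

Step 5
Reactants: 6 methyl 4-hydroxy-3-(3-methylbut-2-enyl)-5-[(4-methylphenyl)sulfonylmethyl]benzoate; 7 (tert-butyldimethylsilyloxy)acetaldehyde
Product: 10 methyl (3R)-3-(tert-butyldimethylsilyloxy)-2-hydroxy-8-(3-methylbut-2-enyl)-3,4-dihydro-2H-chromene-6-carboxylate (both C2 anomers), via ortho-quinone methide 8 (not isolated), via open-chain hydroxy aldehyde 9 (not isolated)
Conditions: (S)-2-[diphenyl(trimethylsilyloxy)methyl]pyrrolidine (20 mol%), Na2CO3 (1.5 equiv), 7 (3 equiv), CH2Cl2, 0 °C → rt
Reagents that add atoms: none
Why: Na2CO3 deprotonates the acidic phenol of 6 and the phenoxide expels p-toluenesulfinate (1,4-elimination) to give ortho-quinone methide 8 in low stationary concentration, while the amine condenses with 7 to the (E)-enamine. The enamine carbon adds to the exocyclic CH2 of 8 (Michael addition driven by rearomatisation of ring B), the iminium ion is hydrolysed to aldehyde 9, and the neighbouring phenol adds to the carbonyl group to give lactol 10 and free catalyst. The closest known reaction type is the aminocatalytic Michael addition–hemiacetalisation (formal [4+2] annulation) of aldehydes with ortho-quinone methides generated in situ from 2-(1-tosylalkyl)phenols and base, which gives chroman-2-ols; here the methide carbon is unsubstituted and the aldehyde carries an α-silyloxy group. The one ring formed, the dihydropyran ring of the chroman, closes by 6-exo-trig attack of the phenol oxygen on the aldehyde carbonyl. The stereocentre C3 is controlled by the catalyst: the diphenyl(trimethylsilyloxy)methyl group of the (S)-pyrrolidine shields one face of the s-trans (E)-enamine, and attack of 8 on the open face gives the (3R) configuration, while C2 is an anomeric mixture of no consequence because this carbon becomes a ketone carbon in step 8. The step needs enantiofacial selectivity at the enamine carbon only, because the methide terminus is unsubstituted, and chemoselectivity for C–C bond formation over dimerisation of 8 and N-alkylation of the catalyst; the para ester raises the electrophilicity of 8 and the acidity of the phenol, the hindered amine is a poor N-nucleophile, re-addition of sulfinate is reversible, and 7 is used in excess. Immediate lactol formation takes the α-silyloxy aldehyde out of the enamine and enol equilibria and so protects the new stereocentre.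

Step 6
Reactants: 10 methyl (3R)-3-(tert-butyldimethylsilyloxy)-2-hydroxy-8-(3-methylbut-2-enyl)-3,4-dihydro-2H-chromene-6-carboxylate
Product: 12 methyl 3-[(2R)-2-(tert-butyldimethylsilyloxy)-3-hydroxybutyl]-4-hydroxy-5-(3-methylbut-2-enyl)benzoate (both epimers at the new carbinol carbon), via bromomagnesium aldehyde phenoxide 11 (not isolated)
Conditions: MeMgBr (3.2 equiv), THF, −78 → −40 °C; aq. NH4Cl at −40 °C
Reagents that add atoms: methylmagnesium bromide, C[Mg]Br
Why: Grignard addition to a lactol: the first equivalent of MeMgBr deprotonates the lactol hydroxyl with loss of methane, the resulting ROMgBr lactolate opens to the ArOMgBr aldehyde 11 and a second equivalent adds to its carbonyl group; the para-oxido group makes the methyl ester a vinylogous carbonate anion that is inert at this temperature, the cold quench prevents a 1,2-silyl shift, and the new carbinol centre is removed in step 8.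

Step 7
Reactants: 12 methyl 3-[(2R)-2-(tert-butyldimethylsilyloxy)-3-hydroxybutyl]-4-hydroxy-5-(3-methylbut-2-enyl)benzoate
Product: 13 methyl 3-[(2R)-2-(tert-butyldimethylsilyloxy)-3-hydroxybutyl]-5-(3-methylbut-2-enyl)-4-(prop-2-enyloxy)benzoate
Conditions: allyl bromide, K2CO3, acetone, 50 °C
Reagents that add atoms: allyl bromide, C=CCBr
Why: Williamson etherification: carbonate deprotonates only the phenol, so the secondary alcohol stays free and no alkoxide is formed that could start a silyl shift; the allyl group is chosen because zerovalent palladium removes it at the end without acid.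

Step 8
Reactants: 13 methyl 3-[(2R)-2-(tert-butyldimethylsilyloxy)-3-hydroxybutyl]-5-(3-methylbut-2-enyl)-4-(prop-2-enyloxy)benzoate
Product: 14 methyl 3-[(2R)-2-(tert-butyldimethylsilyloxy)-3-oxobutyl]-5-(3-methylbut-2-enyl)-4-(prop-2-enyloxy)benzoate
Conditions: Dess–Martin periodinane, NaHCO3, CH2Cl2, 0 °C → rt
Reagents that add atoms: none
Why: Dess–Martin oxidation of the secondary alcohol (both epimers converge on one ketone); the buffered, neutral conditions keep the α-silyloxy ketone from epimerising and leave the alkenes alone.

Step 9
Reactants: 14 methyl 3-[(2R)-2-(tert-butyldimethylsilyloxy)-3-oxobutyl]-5-(3-methylbut-2-enyl)-4-(prop-2-enyloxy)benzoate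
Product: 15 methyl 3-[(2R)-2-(tert-butyldimethylsilyloxy)-3-methylbut-3-enyl]-5-(3-methylbut-2-enyl)-4-(prop-2-enyloxy)benzoate
Conditions: Ph3PCH3Br, KN(SiMe3)2, THF, 0 °C; then 14, −78 → 0 °C
Reagents that add atoms: methylenetriphenylphosphorane (made in the flask from Ph3PCH3Br and KN(SiMe3)2), C=P(c1ccccc1)(c1ccccc1)c1ccccc1
Why: Wittig methylenation with the salt-free ylide at low temperature; addition to the unhindered methyl ketone is faster than enolisation, so the α-silyloxy stereocentre should be retained, and the ester and the allyl ether do not react.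

Step 10
Reactants: 16 1-(2,4,6-trihydroxyphenyl)ethanone
Product: 17 1-[2-hydroxy-4,6-bis(prop-2-enyloxy)phenyl]ethanone
Conditions: allyl bromide (2.1 equiv), K2CO3, acetone, reflux
Reagents that add atoms: allyl bromide, C=CCBr
Why: Williamson etherification of two of the three hydroxyls; the hydroxyl chelated to the acetyl group is the least acidic and stays free, and carbonate in acetone favours O- over C-allylation.

Step 11
Reactants: 15 methyl 3-[(2R)-2-(tert-butyldimethylsilyloxy)-3-methylbut-3-enyl]-5-(3-methylbut-2-enyl)-4-(prop-2-enyloxy)benzoate; 17 1-[2-hydroxy-4,6-bis(prop-2-enyloxy)phenyl]ethanone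
Product: 18 1-[2-hydroxy-4,6-bis(prop-2-enyloxy)phenyl]-3-{3-[(2R)-2-(tert-butyldimethylsilyloxy)-3-methylbut-3-enyl]-5-(3-methylbut-2-enyl)-4-(prop-2-enyloxy)phenyl}propane-1,3-dione
Conditions: 17 (2.5 equiv), LiN(SiMe3)2 (5.5 equiv), THF, −78 °C; then 15, −78 °C → rt; aq. NH4Cl
Reagents that add atoms: none
Why: Crossed Claisen condensation: the dilithium phenoxide–enolate of 17 is acylated at carbon by the ester of 15 and deprotonation of the diketone by the excess base drives the equilibrium; the chain stereocentre has no acidic hydrogen under these conditions.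

Step 12
Reactants: 18 1-[2-hydroxy-4,6-bis(prop-2-enyloxy)phenyl]-3-{3-[(2R)-2-(tert-butyldimethylsilyloxy)-3-methylbut-3-enyl]-5-(3-methylbut-2-enyl)-4-(prop-2-enyloxy)phenyl}propane-1,3-dione
Product: 20 2-{3-[(2R)-2-(tert-butyldimethylsilyloxy)-3-methylbut-3-enyl]-5-(3-methylbut-2-enyl)-4-(prop-2-enyloxy)phenyl}-5,7-bis(prop-2-enyloxy)chromen-4-one, via 2-hydroxyflavanone hemiketal 19 (not isolated)
Conditions: NaOAc, AcOH, 90–100 °C
Reagents that add atoms: none
Why: Cyclodehydration of a 1-(2-hydroxyaryl)-1,3-diketone: the phenol adds to the aryl ketone to give hemiketal 19 and acetate-buffered acetic acid eliminates water to the chromone; this is the mildest of the standard protocols, and premature loss of the silyl group would be tolerable because step 14 removes it anyway.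

Step 13
Reactants: 20 2-{3-[(2R)-2-(tert-butyldimethylsilyloxy)-3-methylbut-3-enyl]-5-(3-methylbut-2-enyl)-4-(prop-2-enyloxy)phenyl}-5,7-bis(prop-2-enyloxy)chromen-4-one
Product: 21 2-{3-[(2R)-2-(tert-butyldimethylsilyloxy)-3-methylbut-3-enyl]-4-hydroxy-5-(3-methylbut-2-enyl)phenyl}-5,7-dihydroxychromen-4-one
Conditions: Pd(PPh3)4 (10 mol%), morpholine (excess), THF, rt → 40 °C
Reagents that add atoms: none
Why: Tsuji–Trost deallylation: zerovalent palladium ionises the three aryl allyl ethers to π-allyl complexes, which excess morpholine captures before the ring A phenoxide can be C-allylated; the silyl ether, the prenyl group and the isopropenyl group are not ionised.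

Step 14
Reactants: 21 2-{3-[(2R)-2-(tert-butyldimethylsilyloxy)-3-methylbut-3-enyl]-4-hydroxy-5-(3-methylbut-2-enyl)phenyl}-5,7-dihydroxychromen-4-one
Product: 22 5,7-dihydroxy-2-{4-hydroxy-3-[(2R)-2-hydroxy-3-methylbut-3-enyl]-5-(3-methylbut-2-enyl)phenyl}chromen-4-one (CNP0357492.1)
Conditions: HF·pyridine, pyridine, THF, 0 °C → rt
Reagents that add atoms: none
Why: Fluoride cleavage of a secondary silyl ether; pyridine-buffered HF avoids both phenoxide formation and the strong acid that would cyclise the ortho-prenyl phenol or ionise the allylic carbinol, and the stereocentre is not touched.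

## Compound list

1 | methyl 4-hydroxybenzoate | COC(=O)c1ccc(O)cc1 | starting material
2 | prenyl bromide (1-bromo-3-methylbut-2-ene) | CC(C)=CCBr | starting material
3 | methyl 4-hydroxy-3-(3-methylbut-2-enyl)benzoate | COC(=O)c1ccc(O)c(CC=C(C)C)c1 | intermediate
4 | methyl 3-formyl-4-hydroxy-5-(3-methylbut-2-enyl)benzoate | COC(=O)c1cc(C=O)c(O)c(CC=C(C)C)c1 | intermediate
5 | methyl 4-hydroxy-3-(hydroxymethyl)-5-(3-methylbut-2-enyl)benzoate | COC(=O)c1cc(CO)c(O)c(CC=C(C)C)c1 | intermediate
6 | methyl 4-hydroxy-3-(3-methylbut-2-enyl)-5-[(4-methylphenyl)sulfonylmethyl]benzoate | COC(=O)c1cc(CC=C(C)C)c(O)c(CS(=O)(=O)c2ccc(C)cc2)c1 | intermediate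
7 | (tert-butyldimethylsilyloxy)acetaldehyde | O=CCO[Si](C)(C)C(C)(C)C | starting material
8 | methyl 3-methylidene-5-(3-methylbut-2-enyl)-4-oxocyclohexa-1,5-diene-1-carboxylate (ortho-quinone methide, not isolated) | COC(=O)C1=CC(=C)C(=O)C(CC=C(C)C)=C1 | intermediate
9 | methyl 3-[(2R)-2-(tert-butyldimethylsilyloxy)-3-oxopropyl]-4-hydroxy-5-(3-methylbut-2-enyl)benzoate (open-chain hydroxy aldehyde, not isolated) | COC(=O)c1cc(CC=C(C)C)c(O)c(C[C@@H](O[Si](C)(C)C(C)(C)C)C=O)c1 | intermediate
10 | methyl (3R)-3-(tert-butyldimethylsilyloxy)-2-hydroxy-8-(3-methylbut-2-enyl)-3,4-dihydro-2H-chromene-6-carboxylate (both C2 anomers) | COC(=O)c1cc(CC=C(C)C)c2c(c1)C[C@@H](O[Si](C)(C)C(C)(C)C)C(O)O2 | intermediate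
11 | bromomagnesium 2-[(2R)-2-(tert-butyldimethylsilyloxy)-3-oxopropyl]-4-(methoxycarbonyl)-6-(3-methylbut-2-enyl)phenoxide (ring-opened ArOMgBr salt of the lactol, not isolated) | COC(=O)c1cc(CC=C(C)C)c(O[Mg]Br)c(C[C@@H](O[Si](C)(C)C(C)(C)C)C=O)c1 | intermediate
12 | methyl 3-[(2R)-2-(tert-butyldimethylsilyloxy)-3-hydroxybutyl]-4-hydroxy-5-(3-methylbut-2-enyl)benzoate (both C3 epimers of the chain) | COC(=O)c1cc(CC=C(C)C)c(O)c(C[C@@H](O[Si](C)(C)C(C)(C)C)C(C)O)c1 | intermediate
13 | methyl 3-[(2R)-2-(tert-butyldimethylsilyloxy)-3-hydroxybutyl]-5-(3-methylbut-2-enyl)-4-(prop-2-enyloxy)benzoate | COC(=O)c1cc(CC=C(C)C)c(OCC=C)c(C[C@@H](O[Si](C)(C)C(C)(C)C)C(C)O)c1 | intermediate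
14 | methyl 3-[(2R)-2-(tert-butyldimethylsilyloxy)-3-oxobutyl]-5-(3-methylbut-2-enyl)-4-(prop-2-enyloxy)benzoate | COC(=O)c1cc(CC=C(C)C)c(OCC=C)c(C[C@@H](O[Si](C)(C)C(C)(C)C)C(C)=O)c1 | intermediate
15 | methyl 3-[(2R)-2-(tert-butyldimethylsilyloxy)-3-methylbut-3-enyl]-5-(3-methylbut-2-enyl)-4-(prop-2-enyloxy)benzoate | COC(=O)c1cc(CC=C(C)C)c(OCC=C)c(C[C@@H](O[Si](C)(C)C(C)(C)C)C(C)=C)c1 | intermediate
16 | 1-(2,4,6-trihydroxyphenyl)ethanone | CC(=O)c1c(O)cc(O)cc1O | starting material
17 | 1-[2-hydroxy-4,6-bis(prop-2-enyloxy)phenyl]ethanone | CC(=O)c1c(O)cc(OCC=C)cc1OCC=C | intermediate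
18 | 1-[2-hydroxy-4,6-bis(prop-2-enyloxy)phenyl]-3-{3-[(2R)-2-(tert-butyldimethylsilyloxy)-3-methylbut-3-enyl]-5-(3-methylbut-2-enyl)-4-(prop-2-enyloxy)phenyl}propane-1,3-dione | C=CCOc1cc(O)c(C(=O)CC(=O)c2cc(CC=C(C)C)c(OCC=C)c(C[C@@H](O[Si](C)(C)C(C)(C)C)C(C)=C)c2)c(OCC=C)c1 | intermediate
19 | 2-{3-[(2R)-2-(tert-butyldimethylsilyloxy)-3-methylbut-3-enyl]-5-(3-methylbut-2-enyl)-4-(prop-2-enyloxy)phenyl}-2-hydroxy-5,7-bis(prop-2-enyloxy)-2,3-dihydrochromen-4-one (hemiketal, both C2 epimers, not isolated) | C=CCOc1cc(OCC=C)c2c(c1)OC(O)(CC2=O)c1cc(CC=C(C)C)c(OCC=C)c(C[C@@H](O[Si](C)(C)C(C)(C)C)C(C)=C)c1 | intermediate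
20 | 2-{3-[(2R)-2-(tert-butyldimethylsilyloxy)-3-methylbut-3-enyl]-5-(3-methylbut-2-enyl)-4-(prop-2-enyloxy)phenyl}-5,7-bis(prop-2-enyloxy)chromen-4-one | C=CCOc1cc(OCC=C)c2c(=O)cc(-c3cc(CC=C(C)C)c(OCC=C)c(C[C@@H](O[Si](C)(C)C(C)(C)C)C(C)=C)c3)oc2c1 | intermediate
21 | 2-{3-[(2R)-2-(tert-butyldimethylsilyloxy)-3-methylbut-3-enyl]-4-hydroxy-5-(3-methylbut-2-enyl)phenyl}-5,7-dihydroxychromen-4-one | Oc1cc(O)c2c(=O)cc(-c3cc(CC=C(C)C)c(O)c(C[C@@H](O[Si](C)(C)C(C)(C)C)C(C)=C)c3)oc2c1 | intermediate
22 | 5,7-dihydroxy-2-{4-hydroxy-3-[(2R)-2-hydroxy-3-methylbut-3-enyl]-5-(3-methylbut-2-enyl)phenyl}chromen-4-one | C=C(C)[C@H](O)Cc1cc(-c2cc(=O)c3c(O)cc(O)cc3o2)cc(CC=C(C)C)c1O | target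

## Step count and risks

Total step count: 14. Longest linear sequence: 13 steps (steps 1–9 and 11–14; step 10 is the one-step branch to 17).

**Step 5 (key step).** The methide has no substituent on its terminus. It may therefore dimerise or alkylate the catalyst nitrogen faster than the enamine is formed, and an uncatalysed background addition or a Z-enamine pathway would erode the enantioselectivity. The fallback sets the stereocentre by reagent-controlled reduction; it sets out from 15 of insufficient enantiomeric purity and comes back to 15. HF·pyridine would cleave the silyl ether to the free allylic alcohol methyl 3-[(2R)-2-hydroxy-3-methylbut-3-enyl]-5-(3-methylbut-2-enyl)-4-(prop-2-enyloxy)benzoate F1 (scalemic at this point). Dess–Martin oxidation would then give the isopropenyl ketone methyl 3-(3-methyl-2-oxobut-3-enyl)-5-(3-methylbut-2-enyl)-4-(prop-2-enyloxy)benzoate F2. Corey–Bakshi–Shibata reduction of F2 with (S)-1-methyl-3,3-diphenyltetrahydro-1H,3H-pyrrolo[1,2-c][1,3,2]oxazaborole and catecholborane at −78 °C should return F1 as the (R)-alcohol, the isopropenyl group acting as the large substituent, and tert-butyldimethylsilyl triflate with 2,6-lutidine would regenerate 15. With this loop in reserve the addition can be optimised for conversion alone.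

**Step 6.** The Grignard reagent may attack the methyl ester if the phenoxide is not fully formed, and the ROMgBr alkoxide next to the silyl ether may undergo a 1,2-silyl shift on warming, which would expose the wrong hydroxyl to oxidation. The fallback avoids both; it sets out from 10 and comes back to the route at 14. Oxidation of the lactol (2,2,6,6-tetramethylpiperidin-1-oxyl as catalyst, PhI(OAc)2) would give the lactone methyl (3R)-3-(tert-butyldimethylsilyloxy)-8-(3-methylbut-2-enyl)-2-oxo-3,4-dihydrochromene-6-carboxylate F3. Aminolysis of this aryl ester with N,O-dimethylhydroxylamine hydrochloride and iPrMgCl at −20 °C would give the N-methoxy-N-methylamide methyl 3-{(2R)-2-(tert-butyldimethylsilyloxy)-3-[methoxy(methyl)amino]-3-oxopropyl}-4-hydroxy-5-(3-methylbut-2-enyl)benzoate F4, and allyl bromide with K2CO3 would give its allyl ether methyl 3-{(2R)-2-(tert-butyldimethylsilyloxy)-3-[methoxy(methyl)amino]-3-oxopropyl}-5-(3-methylbut-2-enyl)-4-(prop-2-enyloxy)benzoate F5. MeMgBr (1.3 equiv, −40 °C) should then convert the chelating amide into ketone 14 well below the temperature at which a 4-alkoxybenzoate reacts.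

**Step 9.** The basic ylide may enolise the ketone toward the oxygen-bearing carbon (partial epimerisation) or simply return enolate and leave the conversion incomplete. The fallback is a Peterson olefination that sets out from 14 and comes back at 15. Me3SiCH2MgCl with CeCl3 at −78 °C (a weakly basic, strongly nucleophilic reagent) would add to give the β-hydroxysilane methyl 3-[(2R)-2-(tert-butyldimethylsilyloxy)-3-hydroxy-3-methyl-4-(trimethylsilyl)butyl]-5-(3-methylbut-2-enyl)-4-(prop-2-enyloxy)benzoate F6, and KH in THF at 0 °C would eliminate silanolate to give 15.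

**Step 11.** The 4-alkoxybenzoate is a sluggish acyl donor, so the condensation may stall at the stage of enolate and ester or revert. The fallback is the Baker–Venkataraman sequence, which sets out from 15 and comes back at 18. LiOH in aqueous THF would give the acid 3-[(2R)-2-(tert-butyldimethylsilyloxy)-3-methylbut-3-enyl]-5-(3-methylbut-2-enyl)-4-(prop-2-enyloxy)benzoic acid F7. Steglich esterification with 17 (N-(3-dimethylaminopropyl)-N'-ethylcarbodiimide hydrochloride, 4-(dimethylamino)pyridine) would give the aryl ester 2-acetyl-3,5-bis(prop-2-enyloxy)phenyl 3-[(2R)-2-(tert-butyldimethylsilyloxy)-3-methylbut-3-enyl]-5-(3-methylbut-2-enyl)-4-(prop-2-enyloxy)benzoate F8, and KOtBu in THF would move the aroyl group from oxygen to the enolate carbon to give 18.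

**Step 12.** Hot acetic acid may cleave the silyl ether and then acetylate or ionise the allylic carbinol. The fallback closes the ring without protic acid; it sets out from 18 and comes back at 20. The hemiketal tautomer 19 would be sulfonylated with methanesulfonyl chloride and Et3N at 0 °C to the hemiketal mesylate 2-{3-[(2R)-2-(tert-butyldimethylsilyloxy)-3-methylbut-3-enyl]-5-(3-methylbut-2-enyl)-4-(prop-2-enyloxy)phenyl}-4-oxo-5,7-bis(prop-2-enyloxy)-2,3-dihydrochromen-2-yl methanesulfonate F9. The amine base (1,8-diazabicyclo[5.4.0]undec-7-ene if needed) would then eliminate methanesulfonate by the E1cB path, the C3 hydrogens being α to the C4 ketone, to give 20.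

## Further compounds

F1 | step 5 | methyl 3-[(2R)-2-hydroxy-3-methylbut-3-enyl]-5-(3-methylbut-2-enyl)-4-(prop-2-enyloxy)benzoate | COC(=O)c1cc(CC=C(C)C)c(OCC=C)c(C[C@@H](O)C(C)=C)c1
F2 | step 5 | methyl 3-(3-methyl-2-oxobut-3-enyl)-5-(3-methylbut-2-enyl)-4-(prop-2-enyloxy)benzoate | COC(=O)c1cc(CC=C(C)C)c(OCC=C)c(CC(=O)C(C)=C)c1
F3 | step 6 | methyl (3R)-3-(tert-butyldimethylsilyloxy)-8-(3-methylbut-2-enyl)-2-oxo-3,4-dihydrochromene-6-carboxylate | COC(=O)c1cc(CC=C(C)C)c2c(c1)C[C@@H](O[Si](C)(C)C(C)(C)C)C(=O)O2
F4 | step 6 | methyl 3-{(2R)-2-(tert-butyldimethylsilyloxy)-3-[methoxy(methyl)amino]-3-oxopropyl}-4-hydroxy-5-(3-methylbut-2-enyl)benzoate | COC(=O)c1cc(CC=C(C)C)c(O)c(C[C@@H](O[Si](C)(C)C(C)(C)C)C(=O)N(C)OC)c1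
F5 | step 6 | methyl 3-{(2R)-2-(tert-butyldimethylsilyloxy)-3-[methoxy(methyl)amino]-3-oxopropyl}-5-(3-methylbut-2-enyl)-4-(prop-2-enyloxy)benzoate | COC(=O)c1cc(CC=C(C)C)c(OCC=C)c(C[C@@H](O[Si](C)(C)C(C)(C)C)C(=O)N(C)OC)c1
F6 | step 9 | methyl 3-[(2R)-2-(tert-butyldimethylsilyloxy)-3-hydroxy-3-methyl-4-(trimethylsilyl)butyl]-5-(3-methylbut-2-enyl)-4-(prop-2-enyloxy)benzoate (both C3 epimers) | COC(=O)c1cc(CC=C(C)C)c(OCC=C)c(C[C@@H](O[Si](C)(C)C(C)(C)C)C(C)(O)C[Si](C)(C)C)c1
F7 | step 11 | 3-[(2R)-2-(tert-butyldimethylsilyloxy)-3-methylbut-3-enyl]-5-(3-methylbut-2-enyl)-4-(prop-2-enyloxy)benzoic acid | OC(=O)c1cc(CC=C(C)C)c(OCC=C)c(C[C@@H](O[Si](C)(C)C(C)(C)C)C(C)=C)c1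
F8 | step 11 | 2-acetyl-3,5-bis(prop-2-enyloxy)phenyl 3-[(2R)-2-(tert-butyldimethylsilyloxy)-3-methylbut-3-enyl]-5-(3-methylbut-2-enyl)-4-(prop-2-enyloxy)benzoate | CC(=O)c1c(OCC=C)cc(OCC=C)cc1OC(=O)c1cc(CC=C(C)C)c(OCC=C)c(C[C@@H](O[Si](C)(C)C(C)(C)C)C(C)=C)c1
F9 | step 12 | 2-{3-[(2R)-2-(tert-butyldimethylsilyloxy)-3-methylbut-3-enyl]-5-(3-methylbut-2-enyl)-4-(prop-2-enyloxy)phenyl}-4-oxo-5,7-bis(prop-2-enyloxy)-2,3-dihydrochromen-2-yl methanesulfonate | C=CCOc1cc(OCC=C)c2c(c1)OC(OS(C)(=O)=O)(CC2=O)c1cc(CC=C(C)C)c(OCC=C)c(C[C@@H](O[Si](C)(C)C(C)(C)C)C(C)=C)c1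
A1 | alternative 1 | (3R)-3-(tert-butyldimethylsilyloxy)-2,10-dimethylundeca-1,9-dien-6-one | CC(C)=CCCC(=O)CC[C@@H](O[Si](C)(C)C(C)(C)C)C(C)=C
A2 | alternative 1 | {2-[5,7-bis(methoxymethoxy)-4-oxochromen-2-yl]-3-(dimethylamino)prop-2-enylidene}dimethylammonium hexafluorophosphate | COCOc1cc(OCOC)c2c(=O)cc(C(=CN(C)C)C=[N+](C)C)oc2c1.F[P-](F)(F)(F)(F)F
A3 | alternative 1 | 2-{3-[(2R)-2-(tert-butyldimethylsilyloxy)-3-methylbut-3-enyl]-4-hydroxy-5-(3-methylbut-2-enyl)phenyl}-5,7-bis(methoxymethoxy)chromen-4-one | COCOc1cc(OCOC)c2c(=O)cc(-c3cc(CC=C(C)C)c(O)c(C[C@@H](O[Si](C)(C)C(C)(C)C)C(C)=C)c3)oc2c1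
A4 | alternative 2 | 5,7-bis(methoxymethoxy)-2-[4-(methoxymethoxy)-3,5-bis(3-methylbut-2-enyl)phenyl]chromen-4-one | COCOc1cc(OCOC)c2c(=O)cc(-c3cc(CC=C(C)C)c(OCOC)c(CC=C(C)C)c3)oc2c1
A5 | alternative 2 | 2-{3-{[(2R)-3,3-dimethyloxiran-2-yl]methyl}-4-(methoxymethoxy)-5-(3-methylbut-2-enyl)phenyl}-5,7-bis(methoxymethoxy)chromen-4-one | COCOc1cc(OCOC)c2c(=O)cc(-c3cc(CC=C(C)C)c(OCOC)c(C[C@H]4OC4(C)C)c3)oc2c1
A6 | alternative 3 | 6-{4-{3-[(2R)-2-(tert-butyldimethylsilyloxy)-3-methylbut-3-enyl]-4-(methoxymethoxy)-5-(3-methylbut-2-enyl)phenyl}-2,4-dioxobutyl}-4-hydroxypyran-2-one | O=C(CC(=O)Cc1cc(O)cc(=O)o1)c1cc(CC=C(C)C)c(OCOC)c(C[C@@H](O[Si](C)(C)C(C)(C)C)C(C)=C)c1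
A7 | alternative 3 | 1-{3-[(2R)-2-(tert-butyldimethylsilyloxy)-3-methylbut-3-enyl]-4-(methoxymethoxy)-5-(3-methylbut-2-enyl)phenyl}-3-(2,4,6-trihydroxyphenyl)propane-1,3-dione | O=C(CC(=O)c1cc(CC=C(C)C)c(OCOC)c(C[C@@H](O[Si](C)(C)C(C)(C)C)C(C)=C)c1)c1c(O)cc(O)cc1O
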